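**Retrosynthetic overview**
- Feature: with O1 taken out of the dihydropyran, C6–C2–C3–C4–C5 form a cyclopentanone (C6 = carbonyl carbon) whose C2 methyl, C3 CH2OH and C4 acetate arm are all-trans. The pyran is therefore made by oxygen insertion into a carbocycle, not by cyclisation.
- Late disconnections: the side-chain ester C–O (tert-butyl exchanged for hydroxytyrosol), C5–CO2Me (trichloroacetylation and methanolysis of the C5=C6 enol ether), and O1–C2 (Baeyer–Villiger oxidation with retention at C2).
- Key disconnection: C3–CH2Si and C2–CH3, both formed in one flask on (S)-4-(tert-butoxycarbonylmethyl)cyclopent-2-enone by copper-catalysed silylmethyl Grignard addition and enolate methylation.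
- The enone comes from the enzymatically derived cyclopentenediol monoacetate by Pd allylic alkylation (sets C4), demethoxycarbonylation and allylic oxidation.
- Ring order: the five-membered carbocycle is bought; the only ring made is the pyran, by ring expansion in step 8; the arene arrives with hydroxytyrosol.

Key step: step 5

Remark: ring atoms carry the pyran numbering of the target throughout (O1, C2 methyl, C3, C4, C5, C6). Compound 4 is an inconsequential mixture of epimers at the malonate carbon, and 15 and 16 are anomeric mixtures. TBS = tert-butyldimethylsilyl.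

**Step 1**
Reactants: 1 (1S,4R)-cis-4-acetoxycyclopent-2-en-1-ol; 2 tert-butyl methyl malonate
Product: 4 tert-butyl methyl 2-[(1R,4S)-4-hydroxycyclopent-2-en-1-yl]malonate (cis; epimers at the malonate carbon), via sodium enolate of the malonate 3 (not isolated)
Conditions: 2, NaH, THF, 0 °C; then 1, Pd(PPh3)4 (3 mol %), THF, rt → 45 °C
Reagents that add atoms: none
Why: Tsuji–Trost allylic alkylation, in which Pd(0) ionises the acetate with inversion and the soft malonate anion attacks the π-allyl anti to palladium at the terminus remote from the hydroxyl, so net retention should give the cis-1,4 product and fix the future C4 configuration.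

**Step 2**
Reactants: 4 tert-butyl methyl 2-[(1R,4S)-4-hydroxycyclopent-2-en-1-yl]malonate
Product: 5 tert-butyl 2-[(1S,4S)-4-hydroxycyclopent-2-en-1-yl]acetate (cis)
Conditions: LiCl, H2O, DMSO, 135 °C
Reagents that add atoms: none
Why: Krapcho dealkoxycarbonylation, in which chloride cleaves only the methyl ester by SN2 at CH3 (not possible at tert-butyl) and the resulting malonate half-carboxylate loses CO2, leaving the ring stereocentres untouched.

**Step 3**
Reactants: 5 tert-butyl 2-[(1S,4S)-4-hydroxycyclopent-2-en-1-yl]acetate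
Product: 6 tert-butyl (S)-2-(4-oxocyclopent-2-en-1-yl)acetate
Conditions: activated MnO2, CH2Cl2, rt
Reagents that add atoms: none
Why: Allylic alcohol oxidation with manganese dioxide under neutral conditions, which should leave the γ-stereocentre (C4) of the enone unracemised; the enone is used promptly.

**Step 4**
Reactants: 7 (chloromethyl)isopropoxydimethylsilane
Product: 8 (isopropoxydimethylsilyl)methylmagnesium chloride (THF solution, titrated)
Conditions: Mg turnings, BrCH2CH2Br (cat.), THF, reflux
Reagents that add atoms: magnesium, [Mg]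
Why: Grignard formation by magnesium insertion into the α-silyl C–Cl bond, the standard preparation of this hydroxymethyl anion equivalent.

**Step 5**
Reactants: 6 tert-butyl (S)-2-(4-oxocyclopent-2-en-1-yl)acetate; 8 (isopropoxydimethylsilyl)methylmagnesium chloride; 9 iodomethane
Product: 11 tert-butyl 2-[(1S,2S,3R)-2-{[isopropoxy(dimethyl)silyl]methyl}-3-methyl-4-oxocyclopentyl]acetate (all-trans), via chloromagnesium enolate 10 (not isolated)
Conditions: 8 (1.3 equiv), CuI (10 mol %), THF, −78 °C; then HMPA, MeI (5 equiv), −78 → −20 °C; aq. NH4Cl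
Reagents that add atoms: iodomethane (9), CI
Why: CuI and 8 form a silylmethylcuprate that π-complexes the enone, adds oxidatively at C3 and reductively eliminates to the C6/C2 chloromagnesium enolate 10, which in the presence of HMPA is C-methylated at C2 by SN2 on iodomethane. The closest known reaction type is the three-component coupling of 4-substituted cyclopentenones (organocopper conjugate addition, then enolate alkylation), combined with the copper-catalysed 1,4-addition of the silylmethyl Grignard reagent as a hydroxymethyl anion equivalent. No ring is closed; the step forms the C3–CH2Si and C2–CH3 bonds on the existing five-membered ring. C3 is set by attack of the copper reagent on the enone face opposite the C4 CH2CO2tBu arm (3,4-trans), and C2 by approach of iodomethane to the enolate face opposite the new C3 silylmethyl group (2,3-trans), which is also the thermodynamically preferred epimer. The step needs 1,4- over 1,2- and ester addition (copper catalysis at −78 °C and the hindered tert-butyl ester), enolate regiochemistry at C2 and not C5 (fixed by the conjugate addition itself), and mono- over polymethylation (excess iodomethane with HMPA at low temperature to outrun proton exchange between 10 and 11).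

**Step 6**
Reactants: 11 tert-butyl 2-[(1S,2S,3R)-2-{[isopropoxy(dimethyl)silyl]methyl}-3-methyl-4-oxocyclopentyl]acetate
Product: 12 tert-butyl 2-[(1S,2S,3R)-2-(hydroxymethyl)-3-methyl-4-oxocyclopentyl]acetate
Conditions: 30% H2O2, KF, KHCO3, THF/MeOH, rt
Reagents that add atoms: hydrogen peroxide, OO
Why: Tamao–Fleming oxidation, in which a fluoride-activated silyl peroxide undergoes a 1,2-shift of the CH2 group from silicon to oxygen; the ring stereocentres are not involved and the ketone and tert-butyl ester tolerate the buffered peroxide.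

**Step 7**
Reactants: 12 tert-butyl 2-[(1S,2S,3R)-2-(hydroxymethyl)-3-methyl-4-oxocyclopentyl]acetate
Product: 13 tert-butyl 2-[(1S,2S,3R)-2-{[tert-butyl(dimethyl)silyl]oxymethyl}-3-methyl-4-oxocyclopentyl]acetate
Conditions: TBSCl, imidazole, DMF, rt
Reagents that add atoms: tert-butyldimethylsilyl chloride, CC(C)(C)[Si](C)(C)Cl
Why: Standard silylation of a primary alcohol, which blocks lactonisation onto the arm ester and protects the alcohol through the oxidation, reduction and acylation steps.

**Step 8**
Reactants: 13 tert-butyl 2-[(1S,2S,3R)-2-{[tert-butyl(dimethyl)silyl]oxymethyl}-3-methyl-4-oxocyclopentyl]acetate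
Product: 14 tert-butyl 2-[(2R,3R,4S)-3-{[tert-butyl(dimethyl)silyl]oxymethyl}-2-methyl-6-oxooxan-4-yl]acetate (δ-lactone)
Conditions: mCPBA, NaHCO3, CH2Cl2, 0 °C → rt
Reagents that add atoms: 3-chloroperoxybenzoic acid, OOC(=O)c1cccc(Cl)c1
Why: Baeyer–Villiger oxidation, in which the secondary C2 migrates in preference to the primary C5H2 within the Criegee adduct and does so with retention, so O1 is inserted between C6 and C2 without changing the C2 configuration.

**Step 9**
Reactants: 14 tert-butyl 2-[(2R,3R,4S)-3-{[tert-butyl(dimethyl)silyl]oxymethyl}-2-methyl-6-oxooxan-4-yl]acetate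
Product: 15 tert-butyl 2-[(2R,3R,4S)-3-{[tert-butyl(dimethyl)silyl]oxymethyl}-6-hydroxy-2-methyloxan-4-yl]acetate (lactol)
Conditions: DIBAL-H (1.1 equiv), CH2Cl2, −78 °C; Rochelle salt
Reagents that add atoms: none
Why: DIBAL half-reduction of a lactone, whose tetrahedral aluminium hemiacetal is stable at −78 °C, while the hindered tert-butyl ester should react much more slowly.

**Step 10**
Reactants: 15 tert-butyl 2-[(2R,3R,4S)-3-{[tert-butyl(dimethyl)silyl]oxymethyl}-6-hydroxy-2-methyloxan-4-yl]acetate
Product: 17 tert-butyl 2-[(2R,3R,4R)-3-{[tert-butyl(dimethyl)silyl]oxymethyl}-2-methyl-3,4-dihydro-2H-pyran-4-yl]acetate, via anomeric mesylate 16 (not isolated)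
Conditions: MsCl, Et3N, CH2Cl2, −20 °C → reflux
Reagents that add atoms: none
Why: Lactol dehydration to a glycal, in which the anomeric mesylate ionises to the oxocarbenium ion and triethylamine removes H-5, giving the C5=C6 enol ether without touching C2–C4.

**Step 11**
Reactants: 17 tert-butyl 2-[(2R,3R,4R)-3-{[tert-butyl(dimethyl)silyl]oxymethyl}-2-methyl-3,4-dihydro-2H-pyran-4-yl]acetate
Product: 18 tert-butyl 2-[(2R,3R,4S)-3-{[tert-butyl(dimethyl)silyl]oxymethyl}-2-methyl-5-(trichloroacetyl)-3,4-dihydro-2H-pyran-4-yl]acetate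
Conditions: Cl3CCOCl, pyridine, CH2Cl2, 0 °C → rt
Reagents that add atoms: trichloroacetyl chloride, ClC(=O)C(Cl)(Cl)Cl
Why: Electrophilic C-acylation of a cyclic enol ether, in which the nucleophilic C5 attacks the acylpyridinium species and the oxocarbenium ion loses H-5 to restore the enol ether, as used to install the C4 carboxyl of iridoid enol ethers.

**Step 12**
Reactants: 18 tert-butyl 2-[(2R,3R,4S)-3-{[tert-butyl(dimethyl)silyl]oxymethyl}-2-methyl-5-(trichloroacetyl)-3,4-dihydro-2H-pyran-4-yl]acetate
Product: 19 methyl (2R,3R,4S)-4-(2-tert-butoxy-2-oxoethyl)-3-{[tert-butyl(dimethyl)silyl]oxymethyl}-2-methyl-3,4-dihydro-2H-pyran-5-carboxylate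
Conditions: NaOMe (cat.), MeOH, 0 °C → rt
Reagents that add atoms: methanol, CO
Why: Haloform-type cleavage, in which methoxide adds to the trichloromethyl ketone and expels CCl3−, giving the methyl β-alkoxyacrylate while the tert-butyl ester and silyl ether are inert to catalytic methoxide.

**Step 13**
Reactants: 19 methyl (2R,3R,4S)-4-(2-tert-butoxy-2-oxoethyl)-3-{[tert-butyl(dimethyl)silyl]oxymethyl}-2-methyl-3,4-dihydro-2H-pyran-5-carboxylate
Product: 21 2-[(2R,3R,4S)-3-{[tert-butyl(dimethyl)silyl]oxymethyl}-5-(methoxycarbonyl)-2-methyl-3,4-dihydro-2H-pyran-4-yl]acetic acid, via trimethylsilyl ester 20 (not isolated)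
Conditions: TMSOTf, 2,6-lutidine, CH2Cl2, 0 °C; then pH 7 buffer
Reagents that add atoms: none
Why: Silyl triflate-mediated tert-butyl ester cleavage (O-silylation of the ester, loss of isobutene, hydrolysis of the silyl ester on work-up) under base-buffered conditions, which should spare the primary TBS ether, the methyl ester and the vinylogous carbonate.

**Step 14**
Reactants: 22 hydroxytyrosol
Product: 23 tert-butyl{2-[3,4-bis(tert-butyldimethylsilyloxy)phenyl]ethoxy}dimethylsilane (tris-TBS hydroxytyrosol)
Conditions: TBSCl (3.5 equiv), imidazole, DMF, rt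
Reagents that add atoms: tert-butyldimethylsilyl chloride, CC(C)(C)[Si](C)(C)Cl
Why: Exhaustive silylation of the two phenols and the primary alcohol under standard imidazole catalysis.

**Step 15**
Reactants: 23 tris-TBS hydroxytyrosol
Product: 24 2-[3,4-bis(tert-butyldimethylsilyloxy)phenyl]ethanol
Conditions: CSA (cat.), MeOH/CH2Cl2, 0 °C
Reagents that add atoms: none
Why: Acid-catalysed methanolysis of silyl ethers, which is much faster for the primary alkyl silyl ether than for the weakly basic aryl silyl ethers, so only the aliphatic hydroxyl should be released.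

**Step 16**
Reactants: 21 2-[(2R,3R,4S)-3-{[tert-butyl(dimethyl)silyl]oxymethyl}-5-(methoxycarbonyl)-2-methyl-3,4-dihydro-2H-pyran-4-yl]acetic acid; 24 2-[3,4-bis(tert-butyldimethylsilyloxy)phenyl]ethanol
Product: 25 methyl (2R,3R,4S)-4-(2-{2-[3,4-bis(tert-butyldimethylsilyloxy)phenyl]ethoxy}-2-oxoethyl)-3-{[tert-butyl(dimethyl)silyl]oxymethyl}-2-methyl-3,4-dihydro-2H-pyran-5-carboxylate
Conditions: DCC, DMAP (cat.), CH2Cl2, 0 °C → rt
Reagents that add atoms: none
Why: Steglich esterification of an unhindered acid with a primary alcohol; no free hydroxyl or phenol is present to compete.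

**Step 17**
Reactants: 25 tris-silyl ether of the target
Product: 26 methyl (2R,3R,4S)-4-{2-[2-(3,4-dihydroxyphenyl)ethoxy]-2-oxoethyl}-3-(hydroxymethyl)-2-methyl-3,4-dihydro-2H-pyran-5-carboxylate (target)
Conditions: TBAF, AcOH (1:1), THF, 0 °C → rt
Reagents that add atoms: none
Why: Fluoride-mediated desilylation of the two aryl and one alkyl silyl ethers, buffered with acetic acid so that neither a catecholate nor a free alkoxide (which could lactonise onto the arm ester) builds up.

**Compound list**
1 | (1S,4R)-cis-4-acetoxycyclopent-2-en-1-ol | O[C@@H]1C=C[C@H](OC(C)=O)C1 | starting material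
2 | tert-butyl methyl malonate | COC(=O)CC(=O)OC(C)(C)C | starting material
3 | sodium enolate of tert-butyl methyl malonate | [Na+].COC(=O)[CH-]C(=O)OC(C)(C)C | intermediate (not isolated)
4 | tert-butyl methyl 2-[(1R,4S)-4-hydroxycyclopent-2-en-1-yl]malonate | O[C@@H]1C=C[C@H](C(C(=O)OC)C(=O)OC(C)(C)C)C1 | intermediate
5 | tert-butyl 2-[(1S,4S)-4-hydroxycyclopent-2-en-1-yl]acetate | O[C@@H]1C=C[C@H](CC(=O)OC(C)(C)C)C1 | intermediate
6 | tert-butyl (S)-2-(4-oxocyclopent-2-en-1-yl)acetate | C1C(=O)C=C[C@@H]1CC(=O)OC(C)(C)C | intermediate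
7 | (chloromethyl)isopropoxydimethylsilane | CC(C)O[Si](C)(C)CCl | starting material
8 | (isopropoxydimethylsilyl)methylmagnesium chloride | CC(C)O[Si](C)(C)C[Mg]Cl | intermediate
9 | iodomethane | CI | starting material
10 | chloromagnesium enolate of the conjugate adduct | C1C(O[Mg]Cl)=C[C@@H](C[Si](C)(C)OC(C)C)[C@@H]1CC(=O)OC(C)(C)C | intermediate (not isolated)
11 | tert-butyl 2-[(1S,2S,3R)-2-{[isopropoxy(dimethyl)silyl]methyl}-3-methyl-4-oxocyclopentyl]acetate | C1C(=O)[C@H](C)[C@@H](C[Si](C)(C)OC(C)C)[C@@H]1CC(=O)OC(C)(C)C | intermediate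
12 | tert-butyl 2-[(1S,2S,3R)-2-(hydroxymethyl)-3-methyl-4-oxocyclopentyl]acetate | C1C(=O)[C@H](C)[C@@H](CO)[C@@H]1CC(=O)OC(C)(C)C | intermediate
13 | tert-butyl 2-[(1S,2S,3R)-2-{[tert-butyl(dimethyl)silyl]oxymethyl}-3-methyl-4-oxocyclopentyl]acetate | C1C(=O)[C@H](C)[C@@H](CO[Si](C)(C)C(C)(C)C)[C@@H]1CC(=O)OC(C)(C)C | intermediate
14 | tert-butyl 2-[(2R,3R,4S)-3-{[tert-butyl(dimethyl)silyl]oxymethyl}-2-methyl-6-oxooxan-4-yl]acetate | C1C(=O)O[C@H](C)[C@@H](CO[Si](C)(C)C(C)(C)C)[C@@H]1CC(=O)OC(C)(C)C | intermediate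
15 | tert-butyl 2-[(2R,3R,4S)-3-{[tert-butyl(dimethyl)silyl]oxymethyl}-6-hydroxy-2-methyloxan-4-yl]acetate | C1C(O)O[C@H](C)[C@@H](CO[Si](C)(C)C(C)(C)C)[C@@H]1CC(=O)OC(C)(C)C | intermediate
16 | anomeric mesylate of 15 | C1C(OS(C)(=O)=O)O[C@H](C)[C@@H](CO[Si](C)(C)C(C)(C)C)[C@@H]1CC(=O)OC(C)(C)C | intermediate (not isolated)
17 | tert-butyl 2-[(2R,3R,4R)-3-{[tert-butyl(dimethyl)silyl]oxymethyl}-2-methyl-3,4-dihydro-2H-pyran-4-yl]acetate | C1=CO[C@H](C)[C@@H](CO[Si](C)(C)C(C)(C)C)[C@@H]1CC(=O)OC(C)(C)C | intermediate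
18 | tert-butyl 2-[(2R,3R,4S)-3-{[tert-butyl(dimethyl)silyl]oxymethyl}-2-methyl-5-(trichloroacetyl)-3,4-dihydro-2H-pyran-4-yl]acetate | ClC(Cl)(Cl)C(=O)C1=CO[C@H](C)[C@@H](CO[Si](C)(C)C(C)(C)C)[C@@H]1CC(=O)OC(C)(C)C | intermediate
19 | methyl (2R,3R,4S)-4-(2-tert-butoxy-2-oxoethyl)-3-{[tert-butyl(dimethyl)silyl]oxymethyl}-2-methyl-3,4-dihydro-2H-pyran-5-carboxylate | COC(=O)C1=CO[C@H](C)[C@@H](CO[Si](C)(C)C(C)(C)C)[C@@H]1CC(=O)OC(C)(C)C | intermediate
20 | trimethylsilyl ester of 21 | COC(=O)C1=CO[C@H](C)[C@@H](CO[Si](C)(C)C(C)(C)C)[C@@H]1CC(=O)O[Si](C)(C)C | intermediate (not isolated)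
21 | 2-[(2R,3R,4S)-3-{[tert-butyl(dimethyl)silyl]oxymethyl}-5-(methoxycarbonyl)-2-methyl-3,4-dihydro-2H-pyran-4-yl]acetic acid | COC(=O)C1=CO[C@H](C)[C@@H](CO[Si](C)(C)C(C)(C)C)[C@@H]1CC(=O)O | intermediate
22 | hydroxytyrosol | OCCc1ccc(O)c(O)c1 | starting material
23 | tert-butyl{2-[3,4-bis(tert-butyldimethylsilyloxy)phenyl]ethoxy}dimethylsilane | CC(C)(C)[Si](C)(C)OCCc1ccc(O[Si](C)(C)C(C)(C)C)c(O[Si](C)(C)C(C)(C)C)c1 | intermediate
24 | 2-[3,4-bis(tert-butyldimethylsilyloxy)phenyl]ethanol | OCCc1ccc(O[Si](C)(C)C(C)(C)C)c(O[Si](C)(C)C(C)(C)C)c1 | intermediate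
25 | methyl (2R,3R,4S)-4-(2-{2-[3,4-bis(tert-butyldimethylsilyloxy)phenyl]ethoxy}-2-oxoethyl)-3-{[tert-butyl(dimethyl)silyl]oxymethyl}-2-methyl-3,4-dihydro-2H-pyran-5-carboxylate | COC(=O)C1=CO[C@H](C)[C@@H](CO[Si](C)(C)C(C)(C)C)[C@@H]1CC(=O)OCCc1ccc(O[Si](C)(C)C(C)(C)C)c(O[Si](C)(C)C(C)(C)C)c1 | intermediate
26 | methyl (2R,3R,4S)-4-{2-[2-(3,4-dihydroxyphenyl)ethoxy]-2-oxoethyl}-3-(hydroxymethyl)-2-methyl-3,4-dihydro-2H-pyran-5-carboxylate | COC(=O)C1=CO[C@H](C)[C@@H](CO)[C@@H]1CC(=O)OCCc1ccc(O)c(O)c1 | target

**Step count**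
Total: 17 steps. Longest linear sequence: 14 steps (1 → 26 through steps 1–3, 5–13, 16 and 17). Step 4 and steps 14–15 are side branches.

**Steps most likely to fail, with fallbacks**

Step 5. Proton exchange between enolate 10 and the methylated ketone may cause over-methylation and regiochemical scrambling, and C-methylation may be incomplete or lose its 2,3-trans selectivity. The fallback sets out from 6 and returns at 11. It brings the methyl group in by cross-coupling and sets C2 by thermodynamic protonation, so no enolate alkylation is needed. α-Iodination of 6 (I2, pyridine, CH2Cl2, rt) should give tert-butyl (S)-2-(3-iodo-4-oxocyclopent-2-en-1-yl)acetate F1. Stille methylation (Me4Sn, Pd2(dba)3, AsPh3, CuI, NMP, 60 °C) should then give tert-butyl (S)-2-(3-methyl-4-oxocyclopent-2-en-1-yl)acetate F2. Copper-catalysed addition of 8 to this enone anti to the C4 arm (CuI cat., THF, −78 °C, NH4Cl quench), followed by equilibration of C2 with DBU in CH2Cl2 to the all-trans epimer, would return 11.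

Step 11. C-acylation at C5 may be slow next to the branched C4, and the pyridinium chloride formed may add across the enol ether or erode the silyl ether. The fallback sets out from 17 and returns at 19, replacing acylation and haloform cleavage by halogenation and carbonylation. C5 iodination of the enol ether (NIS, cat. AgNO3, MeCN, 60 °C) should give tert-butyl 2-[(2R,3R,4S)-3-{[tert-butyl(dimethyl)silyl]oxymethyl}-5-iodo-2-methyl-3,4-dihydro-2H-pyran-4-yl]acetate F3. Palladium-catalysed methoxycarbonylation of this vinyl iodide (Pd(OAc)2, Xantphos, CO 1 atm, MeOH, Et3N, DMF, 60 °C) would deliver 19 directly.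

Step 17. On desilylation the liberated C3 hydroxymethyl group may transesterify onto the arm ester (δ-lactonisation with expulsion of hydroxytyrosol), and the catechol may oxidise in air under fluoride. The fallback sets out from 21 (with unprotected 22) and returns at 26, so that only one alkyl silyl ether has to be removed and this is done under acidic, non-basic conditions. Mitsunobu esterification of 21 with 22 (PPh3, DIAD, THF, 0 °C), which activates only the aliphatic primary hydroxyl while the carboxylate acts as the nucleophile, should give methyl (2R,3R,4S)-3-{[tert-butyl(dimethyl)silyl]oxymethyl}-4-{2-[2-(3,4-dihydroxyphenyl)ethoxy]-2-oxoethyl}-2-methyl-3,4-dihydro-2H-pyran-5-carboxylate F4. Treatment with HF·pyridine in pyridine/THF at 0 °C would then give 26.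

**Further compounds**
F1 | step 5 | tert-butyl (S)-2-(3-iodo-4-oxocyclopent-2-en-1-yl)acetate | O=C1C(I)=C[C@H](CC(=O)OC(C)(C)C)C1
F2 | step 5 | tert-butyl (S)-2-(3-methyl-4-oxocyclopent-2-en-1-yl)acetate | O=C1C(C)=C[C@H](CC(=O)OC(C)(C)C)C1
F3 | step 11 | tert-butyl 2-[(2R,3R,4S)-3-{[tert-butyl(dimethyl)silyl]oxymethyl}-5-iodo-2-methyl-3,4-dihydro-2H-pyran-4-yl]acetate | IC1=CO[C@H](C)[C@@H](CO[Si](C)(C)C(C)(C)C)[C@@H]1CC(=O)OC(C)(C)C
F4 | step 17 | methyl (2R,3R,4S)-3-{[tert-butyl(dimethyl)silyl]oxymethyl}-4-{2-[2-(3,4-dihydroxyphenyl)ethoxy]-2-oxoethyl}-2-methyl-3,4-dihydro-2H-pyran-5-carboxylate | COC(=O)C1=CO[C@H](C)[C@@H](CO[Si](C)(C)C(C)(C)C)[C@@H]1CC(=O)OCCc1ccc(O)c(O)c1
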